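**Compound numbers used throughout** (full names and SMILES are in the list after the steps): 1 (R)-2-methylglycidol; 2 allyl-extended diol; 3 side-chain diol; 4 its primary tosylate; 5 2,4,6-trihydroxytoluene; 6 C1-isobutyryl methylphloroglucinol; 7 side-chain epoxide (formed in the flask); 8 O4 ether; 9 C3 aldehyde; 10 tris-silyl aldehyde; 11 tosylhydrazone; 12 aryldiazomethane (formed in the flask); 13 silylated dihydrobenzofuran; 14 dihydrobenzofuran triol; 15 C5-prenylated dienone; 16 target.

**Atom labels (those of the target, kept for every intermediate):** ring A = C1 (isobutyryl, prenyl), C2 (C=O), C3, C4 (bears the ring oxygen O4), C5 (methyl, prenyl), C6 (C=O); ring B = O4, C8, C7 together with C3 and C4; C9 = carbinol carbon; O2, O6, O9 = oxygens on C2, C6, C9.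

## Analysis of the target

The target is a dearomatised acylphloroglucinol in which ring A, a cyclohexenedione, shares its C3=C4 double bond with a 2,3-dihydrofuran (ring B: O4, C8, C7), so that O4–C4=C3–C2=O is a vinylogous ester. C8 carries the tertiary carbinol C9 with its methyl group and 4-methylpent-3-enyl chain. There are four stereocentres: the contiguous pair C8 (S) and C9 (S) on the ring-B side, and the two all-carbon quaternary centres C5 (S; methyl, prenyl) and C1 (R; prenyl, isobutyryl), which flank the C6 ketone with their prenyl groups trans. The two pairs are separated by the flat C3=C4 unit, so neither can be expected to control the other. Sensitive groups are three trisubstituted alkenes (no ozonolysis, hydrogenation or strong acid), a tertiary alcohol β to O4 that can cyclise onto the side-chain alkene under acid, and C1, which carries three carbonyl groups and is cleaved by nucleophiles (retro-Claisen). The difficulty lies in a hexasubstituted ring whose every substituent must be placed regiochemically, in two quaternary stereocentres without a neighbouring control element, and in C8 sitting next to the quaternary C9. The strategy rests on one feature: in an aromatic progenitor C7 is a benzylic carbon on C3, ortho to O4, and C8 lies between O4 and C9. A carbene at C7 therefore finds the C8–H bonds of an O4 ether in the 1,5 position, and ring B can be closed by C–H insertion with C9 already in place.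

## Retrosynthetic reasoning

**16 ⇒ 15 (C1–prenyl bond).** The carbon bearing three carbonyl groups is made last, because once formed it cannot be carried through nucleophilic steps. It is made by alkylation and not by acylation: the incoming group should enter the nearly planar ring anti to the larger C5 substituent, so bringing in the prenyl group last places it trans to the C5 prenyl group, as 16 requires. The forward step must give C- and not O-alkylation of a triketone enolate, which a π-allylpalladium electrophile can do.

**15 ⇒ 14 (C5–prenyl bond; ring A becomes aromatic).** Removing the C5 prenyl group gives the aromatic acylphloroglucinol 14. This cut is dictated by the key step, which needs an aromatic ring. It is where the strategy pays: the forward reaction must alkylate the methyl-bearing C5 and not C3 or oxygen, and must choose one face of a flat ring far from C8 and C9, so a chiral catalyst has to do both.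

**14 ⇒ 13 (three O–Si bonds).** The phenols and the tertiary alcohol are masked as silyl ethers for the carbene step. A silyl group is the only common phenol protection that offers the C7 carbene no C–H bond in the 1,5 position on O2, and a free O9–H would invite O–H insertion.

**13 ⇒ 11 via 12 (C7–C8 bond, ring B, C8).** Ring B is opened at C7–C8. What is gained is that the precursor is a simple aryl ether whose only stereocentre, C9, comes from the chiral pool, and that ring B and C8 arise in one step at a carbon that cannot epimerise afterwards. The forward reaction must generate a carbene at C7 and let it select one of the two diastereotopic C8–H bonds.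

**11 ⇒ 10 ⇒ 9 (C7=N bond, O–Si bonds).** The carbene precursor is the sulfonylhydrazone of the C3 aldehyde; only the aldehyde condenses, since the C1 ketone is buried between two silyloxy groups.

**9 ⇒ 8 (C3–C7 bond).** C7 is introduced as a formyl group at the only unsubstituted ring carbon, ortho to the free O2–H, so its position is forced. It is introduced after the ether is in place, for the reason given next.

**8 ⇒ 6 + 4 via 7 (O4–C8 bond).** The ether bond is cut so that the whole side chain arrives as one chiral piece. The order matters: in a ring that already carries the C3 formyl group, O4 would be the most hindered and a hydrogen-bonded hydroxyl, and alkylation would go elsewhere. With the C1 ketone as the only ring carbonyl, as in 6, O4 is the para hydroxyl, the most acidic and the only one not held in a hydrogen bond, so it is alkylated selectively. The same ketone blocks C1 and leaves C3 as the single site for the later formylation. A sulfonate on a CH2 next to a quaternary carbon does not undergo direct displacement; 4 is therefore used as the precursor of epoxide 7, which a phenoxide opens readily at its CH2.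

**6 ⇒ 5 (C1–acyl bond).** Friedel–Crafts acylation of the symmetrical triol 5; its two free positions are equivalent.

**4 ⇒ 3 ⇒ 2 ⇒ 1 (side chain).** The chain is cut between the two CH2 groups next to C9 (an allyl nucleophile opening epoxide 1 at its CH2), and the trisubstituted alkene is made by cross-metathesis. C9 is taken unchanged from 1.

## Alternatives that were turned down

**Alternative 1:** Ring A is cut at C3–C4 and C1–C6. This gives a three-carbon nucleophile, the dianion of 5-methylhexane-2,4-dione A2, and a three-carbon bis-electrophile A3, the imidazolide methyl ester of 2-methyl-2-prenylmalonic acid, in which C5 is already quaternary and stereodefined. In the forward key step the terminal carbon of the dianion of A2 is acylated by the imidazolide carbonyl of A3 (C3–C4), and the central carbon then closes on the ester (C1–C6) to give the enolised trione A1.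
- For it: C5 is fixed before ring A exists, so there is no dearomatisation, no C5-versus-C3 question and no face to select. The isobutyryl group arrives with A2, and ring A is made in one operation.
- Against it: both acylations occur at carbonyls attached to a quaternary carbon, and the closure is a reversible Claisen condensation whose product can reopen. Single-enantiomer A3 depends on desymmetrising a malonate whose two ester groups differ only through a methyl/prenyl distinction.
- More important, A1 contains none of ring B. C3 must still be alkylated with a ten-carbon unit, O4 (and not O2, which flanks C3 equally) must be bonded to C8, and C8/C9 must be created on a chain with two trisubstituted alkenes of similar reactivity.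
- Comparison: on C5 this route is stronger than the chosen one, whose weakest step is the C5 prenylation. In exchange the chosen route takes C9 from the chiral pool, makes C8 in one ring-closing step, and settles the regiochemistry of ring B through aromatic substitution patterns. The step count would be similar, with the risk spread over more steps.

**Alternative 2:** The cut is at C2–C3, and that bond closes ring A. Heating dioxinone A5 sets off a retro-hetero-Diels–Alder fragmentation that unmasks an acylketene (C6 carbonyl, C1, ketene carbon C2). The nucleophilic β-carbon C3 of the dihydrofuran enol ether adds to C2, and loss of the C3 proton gives the vinylogous ester dione A4.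
- For it: the ring closure is neutral and needs no reagent. C5, C8 and C9 are all in place beforehand, so again no dearomatisation, and the vinylogous ester of the target is formed directly.
- Against it: A5 is far from commercial materials. It needs a 2,3-dihydrofuran substituted at its enol-ether carbon by the quaternary C5, with three stereocentres and an acid-labile enol ether carried through the dioxinone chemistry.
- A4 also has a bare CH2 at C1. Two further C–C bonds (isobutyryl, then prenyl) must be made there, the second with the same weak, remote stereocontrol that the chosen route faces in its last step.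
- Comparison: stronger than the chosen route on C5, equal on C1, clearly weaker on step economy and on the stability of intermediates. The chosen route instead reaches its key-step precursor in eight steps of aromatic and protecting-group chemistry.

**Alternative 3:** The cuts are C3–C7 and O4–C8, both in ring B. In the forward key step the C3–I bond of iodophenol A7 adds oxidatively to zerovalent palladium, the unsubstituted vinyl end of isoprene A8 inserts to give C3–C7 and a π-allyl complex, and the O4 phenoxide attacks C8 under a chiral ligand. The product is the 2-isopropenyl dihydrobenzofuran A6.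
- For it: ring B comes from the commodity diene A8 in one step, and C8 is set by a catalyst on a substrate with no other stereocentre, so there is no mismatched case.
- C9 would follow by oxidative cleavage of A6 to the methyl ketone A9 and chelation-controlled addition of the Grignard reagent A10. The Cram chelate model (magnesium held between O4 and the carbonyl oxygen, attack anti to C7) predicts the C8/C9 relationship of the target. On this pair the alternative is as strong as the chosen route and shorter in fragment synthesis.
- Against it: A7 needs O4 free and O2/O6 protected, yet O4 is the most hindered hydroxyl of such a ring, so the regiochemical problem returns without the solution that the C1 ketone provides.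
- Enantioselection in the heteroannulation of the doubly ortho-substituted, electron-rich A7 with A8 is not assured, and the isopropenyl group of A6 must be cleaved oxidatively next to an electron-rich arene.
- In A9 the catalyst-made C8 centre sits α to a ketone and can be lost by enolisation under the basic Grignard conditions. The acetal protecting groups must later be removed with acid in the presence of the tertiary alcohol and the alkenes. C1 acylation and the same two prenylations remain.
- Comparison: the chosen route gives up the one-step ring B but fixes C9 by a stereocentre that no step touches, and makes C8 at a carbon that cannot epimerise afterwards. The heteroannulation logic is kept as the fallback for the key step.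

Key step: step 9

Remark on the chemistry: (2R)-(2-methyloxiran-2-yl)methanol, compound 1, and tert-butyl 3-methylbut-2-en-1-yl carbonate are taken as purchasable (each is otherwise one step, a Sharpless epoxidation of 2-methylprop-2-en-1-ol and a carbonate formation from prenol); 15 is drawn as one of its enol tautomers.

## Route

**Step 1**
Reactants: 1 (2R)-(2-methyloxiran-2-yl)methanol
Product: 2 (2S)-2-methylhept-6-ene-1,2-diol
Conditions: allylmagnesium chloride (2.5 equiv), CuBr·SMe2 (10 mol %), THF, −30 → 0 °C; aq. NH4Cl
Reagents that add atoms: allylmagnesium chloride, C=CC[Mg]Cl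
Why: Copper-catalysed Grignard opening of a 2,2-disubstituted epoxide takes place at the unsubstituted CH2 (SN2), after the first equivalent has deprotonated the hydroxyl; the quaternary stereocentre is not touched, and its descriptor changes from R to S only because the CIP ranks of the two CH2 groups swap.

**Step 2**
Reactants: 2 (2S)-2-methylhept-6-ene-1,2-diol
Product: 3 (2S)-2,6-dimethylhept-5-ene-1,2-diol
Conditions: 2-methylbut-2-ene (excess, co-solvent), second-generation Grubbs catalyst (3 mol %), CH2Cl2, 40 °C
Reagents that add atoms: 2-methylbut-2-ene, CC=C(C)C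
Why: Olefin cross-metathesis of a terminal alkene with excess 2-methylbut-2-ene turns the vinyl end into the isopropylidene end with loss of propene; the free diol is tolerated and C9 is remote.

**Step 3**
Reactants: 3 (2S)-2,6-dimethylhept-5-ene-1,2-diol
Product: 4 (2S)-2-hydroxy-2,6-dimethylhept-5-en-1-yl 4-methylbenzenesulfonate
Conditions: TsCl (1.1 equiv), Et3N, DMAP (cat.), CH2Cl2, 0 °C
Reagents that add atoms: 4-methylbenzenesulfonyl chloride, Cc1ccc(cc1)S(Cl)(=O)=O
Why: Sulfonylation distinguishes the primary from the tertiary hydroxyl on steric grounds; the non-volatile hydroxy tosylate is a storable precursor of the volatile epoxide.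

**Step 4**
Reactants: 5 2-methylbenzene-1,3,5-triol (2,4,6-trihydroxytoluene)
Product: 6 2-methyl-1-(2,4,6-trihydroxy-3-methylphenyl)propan-1-one
Conditions: isobutyryl chloride (1.1 equiv), AlCl3 (3.5 equiv), PhNO2/CH2Cl2, 0 °C → rt; aq. HCl
Reagents that add atoms: isobutyryl chloride, CC(C)C(Cl)=O
Why: Friedel–Crafts acylation of a phloroglucinol; the two free ring positions of 5 are equivalent, so one product forms, and the first acyl group deactivates the ring against a second.

**Step 5**
Reactants: 6 2-methyl-1-(2,4,6-trihydroxy-3-methylphenyl)propan-1-one; 4 (2S)-2-hydroxy-2,6-dimethylhept-5-en-1-yl 4-methylbenzenesulfonate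
Product: 8 1-[2,6-dihydroxy-4-{[(2S)-2-hydroxy-2,6-dimethylhept-5-en-1-yl]oxy}-3-methylphenyl]-2-methylpropan-1-one, via epoxide 7 (not isolated)
Conditions: K2CO3 (2.5 equiv), DMF, rt → 80–90 °C, argon
Reagents that add atoms: none
Why: Base closes 4 to the epoxide 7 (intramolecular Williamson reaction), and the phenoxide of 6 opens it at the CH2 terminus. Only the hydroxyl para to the ketone (O4) is free of an intramolecular hydrogen bond and it is the most acidic, the usual site selectivity of 2,4,6-trihydroxyaryl ketones. C9 takes no part, so its configuration is kept.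

**Step 6**
Reactants: 8 1-[2,6-dihydroxy-4-{[(2S)-2-hydroxy-2,6-dimethylhept-5-en-1-yl]oxy}-3-methylphenyl]-2-methylpropan-1-one
Product: 9 2,4-dihydroxy-6-{[(2S)-2-hydroxy-2,6-dimethylhept-5-en-1-yl]oxy}-5-methyl-3-(2-methylpropanoyl)benzaldehyde
Conditions: MgCl2 (3 equiv), Et3N (6 equiv), (CH2O)n (8 equiv), MeCN, reflux; cold aq. citric acid
Reagents that add atoms: paraformaldehyde (as formaldehyde), C=O
Why: Casnati–Skattebøl ortho-formylation: the magnesium phenoxide of O2 delivers formaldehyde to the ortho carbon and the hydroxymethyl intermediate passes hydride to a second formaldehyde. C3 is the only unsubstituted ring carbon, so the position is forced, and the mildly basic medium spares the tertiary alcohol and the alkene.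

**Step 7**
Reactants: 9 2,4-dihydroxy-6-{[(2S)-2-hydroxy-2,6-dimethylhept-5-en-1-yl]oxy}-5-methyl-3-(2-methylpropanoyl)benzaldehyde
Product: 10 2,4-bis[(tert-butyldimethylsilyl)oxy]-6-{[(2S)-2-[(tert-butyldimethylsilyl)oxy]-2,6-dimethylhept-5-en-1-yl]oxy}-5-methyl-3-(2-methylpropanoyl)benzaldehyde
Conditions: TBSOTf (3.6 equiv), 2,6-lutidine (6 equiv), CH2Cl2, −40 °C → rt
Reagents that add atoms: tert-butyldimethylsilyl trifluoromethanesulfonate, CC(C)(C)[Si](C)(C)OS(=O)(=O)C(F)(F)F
Why: A silyl triflate with a hindered pyridine base silylates the two chelated phenols and the tertiary alcohol in one operation; the aldehyde has no α-hydrogen and the hindered ketone is not enolised by lutidine.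

**Step 8**
Reactants: 10 2,4-bis[(tert-butyldimethylsilyl)oxy]-6-{[(2S)-2-[(tert-butyldimethylsilyl)oxy]-2,6-dimethylhept-5-en-1-yl]oxy}-5-methyl-3-(2-methylpropanoyl)benzaldehyde
Product: 11 N'-[(E)-(2,4-bis[(tert-butyldimethylsilyl)oxy]-6-{[(2S)-2-[(tert-butyldimethylsilyl)oxy]-2,6-dimethylhept-5-en-1-yl]oxy}-5-methyl-3-(2-methylpropanoyl)phenyl)methylidene]-4-methylbenzenesulfonohydrazide
Conditions: TsNHNH2 (1.05 equiv), THF, 4 Å molecular sieves, rt
Reagents that add atoms: 4-methylbenzenesulfonohydrazide, Cc1ccc(cc1)S(=O)(=O)NN
Why: Hydrazone condensation; only the aldehyde reacts, because the ketone lies between two silyloxy groups, and aprotic neutral conditions are chosen to keep the aryl silyl ethers.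

**Step 9**
Reactants: 11 the tosylhydrazone named in step 8
Product: 13 1-[(2S)-4,6-bis[(tert-butyldimethylsilyl)oxy]-2-[(2S)-2-[(tert-butyldimethylsilyl)oxy]-6-methylhept-5-en-2-yl]-7-methyl-2,3-dihydro-1-benzofuran-5-yl]-2-methylpropan-1-one, via aryldiazomethane 12 (not isolated)
Conditions: NaH (1.05 equiv), THF, 0 °C; then Rh2(S-PTAD)4 or Rh2(R-PTAD)4 (dirhodium tetrakis[(1-adamantyl)(N-phthalimido)acetate], 1 mol %, matched antipode), BnEt3NCl (10 mol %), 1,4-dioxane, 50 °C, 0.01 M
Reagents that add atoms: none
Why: Deprotonation of 11 and warming expel sulfinate (Bamford–Stevens) to give the aryldiazomethane 12, which the divalent rhodium carboxylate captures with loss of N2 as an electrophilic rhodium aryl carbene at C7. The carbene carbon is ortho to O4, so the C8–H bonds lie in the 1,5 position; insertion is concerted but asynchronous (hydride-like transfer to C7 together with C7–C8 bond formation), helped by lone-pair donation from O4 to the positive charge that develops at C8. The closest known reaction type is the intramolecular 1,5 C–H insertion of aryl carbenes generated from N-tosylhydrazones of 2-alkoxybenzaldehydes and 2-alkoxyaryl ketones, which gives 2-substituted 2,3-dihydrobenzofurans under catalysis by dirhodium tetracarboxylates such as Rh2(OAc)4. Ring B closes through a five-membered cyclic transition state made of C7, C3, C4, O4 and C8; the six-membered alternatives (Si–CH3 of the O2 silyl group, the C9 methyl group) are neither activated nor geometrically preferred, and cyclopropanation of the remote alkene would need a nine-membered ring. C8 is the only new stereocentre and arises with retention from whichever of the two diastereotopic C8–H bonds is replaced; C9 is not touched. The selection is steered by the quaternary C9, whose bulky silyloxy group is expected to turn away from the catalyst wall, and is reinforced by the chiral carboxylate ligands, the antipode being chosen so that catalyst and substrate preferences match. Chemoselectivity over carbene dimerisation and azine formation is secured by generating 12 slowly at high dilution so that it never accumulates. The C1 ketone, twisted out of plane between two silyloxy groups, and the silyl ethers offer no O–H or activated C–H bond to compete.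

**Step 10**
Reactants: 13 the silylated dihydrobenzofuran named in step 9
Product: 14 1-[(2S)-4,6-dihydroxy-2-[(2S)-2-hydroxy-6-methylhept-5-en-2-yl]-7-methyl-2,3-dihydro-1-benzofuran-5-yl]-2-methylpropan-1-one
Conditions: TBAF (6 equiv), THF, 50 °C, argon; aq. NH4Cl
Reagents that add atoms: none
Why: Fluoride cleaves the Si–O bonds; the aryl silyl ethers go at once and the tertiary alkyl silyl ether on warming, under basic conditions that leave the alkene, the tertiary alcohol and both stereocentres untouched.

**Step 11**
Reactants: 14 the triol named in step 10
Product: 15 (2S,7S)-4-hydroxy-2-[(2S)-2-hydroxy-6-methylhept-5-en-2-yl]-7-methyl-7-(3-methylbut-2-en-1-yl)-5-(2-methylpropanoyl)-2,3-dihydro-1-benzofuran-6(7H)-one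
Conditions: Pd2(dba)3 (2.5 mol %), Trost ligand N,N'-(cyclohexane-1,2-diyl)bis[2-(diphenylphosphino)benzamide] (7.5 mol %, antipode fixed in a test run), tert-butyl prenyl carbonate (1.05 equiv), THF, 0 °C
Reagents that add atoms: tert-butyl 3-methylbut-2-en-1-yl carbonate, CC(C)=CCOC(=O)OC(C)(C)C
Why: Proposed new method: the tert-butoxide released on ionisation of the carbonate deprotonates a phenol of 14, and the delocalised phenoxide attacks the CH2 terminus of the π-prenylpalladium cation through carbon; attack at the methyl-bearing C5 gives the cyclohexadienone 15, any O-prenyl ether being re-ionised by zerovalent palladium and so funnelled to C-alkylation, while the chiral pocket of the ligand is asked to choose both the face of C5 and C5 over C3; the closest known reaction types are the palladium-catalysed dearomative allylation of acylphloroglucinols and the ligand-controlled asymmetric allylic dearomatisation of substituted phenols and naphthols, neither shown with a prenyl electrophile on a fully substituted acylphloroglucinol; 15 is more acidic than 14, stays as its weakly nucleophilic anion and should not take up a second prenyl group under these conditions.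

**Step 12**
Reactants: 15 the dienone named in step 11
Product: 16 (2S,5R,7S)-2-[(2S)-2-hydroxy-6-methylhept-5-en-2-yl]-7-methyl-5,7-bis(3-methylbut-2-en-1-yl)-5-(2-methylpropanoyl)-2,3-dihydro-1-benzofuran-4,6(5H,7H)-dione (target)
Conditions: Pd(PPh3)4 (5 mol %), tert-butyl prenyl carbonate (1.5 equiv), THF, 25–40 °C
Reagents that add atoms: tert-butyl 3-methylbut-2-en-1-yl carbonate, CC(C)=CCOC(=O)OC(C)(C)C
Why: Tsuji–Trost allylation: the triketone enolate of 15 attacks the unsubstituted terminus of the π-prenylpalladium cation through C1, O-prenyl enol ethers being reversible under the catalyst, and the base is tert-butoxide so that the retro-Claisen-prone product is not cleaved. The C1 centre is set by C5: the electrophile should approach the face of the nearly planar ring that carries the C5 methyl and not the C5 prenyl group, which places the two prenyl groups trans as in 16.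

## Compound list

1 | (2R)-(2-methyloxiran-2-yl)methanol, (R)-2-methylglycidol | C[C@@]1(CO)CO1 | starting material
2 | (2S)-2-methylhept-6-ene-1,2-diol | C=CCC[C@](C)(O)CO | intermediate
3 | (2S)-2,6-dimethylhept-5-ene-1,2-diol | CC(C)=CCC[C@](C)(O)CO | intermediate
4 | (2S)-2-hydroxy-2,6-dimethylhept-5-en-1-yl 4-methylbenzenesulfonate | CC(C)=CCC[C@](C)(O)COS(=O)(=O)c1ccc(C)cc1 | intermediate
5 | 2-methylbenzene-1,3,5-triol (2,4,6-trihydroxytoluene) | Cc1c(O)cc(O)cc1O | starting material
6 | 2-methyl-1-(2,4,6-trihydroxy-3-methylphenyl)propan-1-one | CC(C)C(=O)c1c(O)cc(O)c(C)c1O | intermediate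
7 | (2S)-2-methyl-2-(4-methylpent-3-en-1-yl)oxirane | CC(C)=CCC[C@@]1(C)CO1 | intermediate (not isolated)
8 | 1-[2,6-dihydroxy-4-{[(2S)-2-hydroxy-2,6-dimethylhept-5-en-1-yl]oxy}-3-methylphenyl]-2-methylpropan-1-one | CC(C)=CCC[C@](C)(O)COc1cc(O)c(C(=O)C(C)C)c(O)c1C | intermediate
9 | 2,4-dihydroxy-6-{[(2S)-2-hydroxy-2,6-dimethylhept-5-en-1-yl]oxy}-5-methyl-3-(2-methylpropanoyl)benzaldehyde | CC(C)=CCC[C@](C)(O)COc1c(C=O)c(O)c(C(=O)C(C)C)c(O)c1C | intermediate
10 | 2,4-bis[(tert-butyldimethylsilyl)oxy]-6-{[(2S)-2-[(tert-butyldimethylsilyl)oxy]-2,6-dimethylhept-5-en-1-yl]oxy}-5-methyl-3-(2-methylpropanoyl)benzaldehyde | CC(C)=CCC[C@](C)(O[Si](C)(C)C(C)(C)C)COc1c(C=O)c(O[Si](C)(C)C(C)(C)C)c(C(=O)C(C)C)c(O[Si](C)(C)C(C)(C)C)c1C | intermediate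
11 | (E)-N-tosylhydrazone of 10 | CC(C)=CCC[C@](C)(O[Si](C)(C)C(C)(C)C)COc1c(/C=N/NS(=O)(=O)c2ccc(C)cc2)c(O[Si](C)(C)C(C)(C)C)c(C(=O)C(C)C)c(O[Si](C)(C)C(C)(C)C)c1C | intermediate (key-step precursor)
12 | aryldiazomethane from 11 (C7 = CHN2) | CC(C)=CCC[C@](C)(O[Si](C)(C)C(C)(C)C)COc1c(C=[N+]=[N-])c(O[Si](C)(C)C(C)(C)C)c(C(=O)C(C)C)c(O[Si](C)(C)C(C)(C)C)c1C | intermediate (not isolated)
13 | 1-[(2S)-4,6-bis[(tert-butyldimethylsilyl)oxy]-2-[(2S)-2-[(tert-butyldimethylsilyl)oxy]-6-methylhept-5-en-2-yl]-7-methyl-2,3-dihydro-1-benzofuran-5-yl]-2-methylpropan-1-one | CC(C)=CCC[C@](C)(O[Si](C)(C)C(C)(C)C)[C@@H]1Cc2c(O1)c(C)c(O[Si](C)(C)C(C)(C)C)c(C(=O)C(C)C)c2O[Si](C)(C)C(C)(C)C | intermediate (key-step product)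
14 | 1-[(2S)-4,6-dihydroxy-2-[(2S)-2-hydroxy-6-methylhept-5-en-2-yl]-7-methyl-2,3-dihydro-1-benzofuran-5-yl]-2-methylpropan-1-one | CC(C)=CCC[C@](C)(O)[C@@H]1Cc2c(O1)c(C)c(O)c(C(=O)C(C)C)c2O | intermediate
15 | (2S,7S)-4-hydroxy-2-[(2S)-2-hydroxy-6-methylhept-5-en-2-yl]-7-methyl-7-(3-methylbut-2-en-1-yl)-5-(2-methylpropanoyl)-2,3-dihydro-1-benzofuran-6(7H)-one | CC(C)=CCC[C@](C)(O)[C@@H]1CC2=C(O1)[C@](C)(CC=C(C)C)C(=O)C(C(=O)C(C)C)=C2O | intermediate
16 | (2S,5R,7S)-2-[(2S)-2-hydroxy-6-methylhept-5-en-2-yl]-7-methyl-5,7-bis(3-methylbut-2-en-1-yl)-5-(2-methylpropanoyl)-2,3-dihydro-1-benzofuran-4,6(5H,7H)-dione | CC(C)=CCC[C@](C)(O)[C@@H]1CC2=C(O1)[C@](C)(CC=C(C)C)C(=O)[C@](CC=C(C)C)(C(=O)C(C)C)C2=O | target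

## Step count and least certain steps

Total step count: 12. Longest linear sequence: 11 steps (steps 1–3 and 5–12); step 4 joins at step 5.

**Step 11 (C5 prenylation).** The most likely failures are alkylation at the wrong site (C3, which is electronically almost equivalent to C5, or oxygen) and poor facial selectivity, because the reacting carbon is far from C8 and C9 and the catalyst must discriminate a flat, fully substituted nucleophile. The fallback uses known chemistry and gives up catalyst control. It sets out from 14: classical base-mediated dearomative C-prenylation of the acylphloroglucinol (prenyl bromide, NaOMe, MeOH, 0 °C) gives 15 together with its C5 epimer, (2S,7R)-4-hydroxy-2-[(2S)-2-hydroxy-6-methylhept-5-en-2-yl]-7-methyl-7-(3-methylbut-2-en-1-yl)-5-(2-methylpropanoyl)-2,3-dihydro-1-benzofuran-6(7H)-one F1. The two are diastereomers because of C8 and C9 and are separated by chromatography; the route is rejoined at 15.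

**Step 9 (key step).** The most likely failures are insufficient discrimination between the two C8–H bonds (the bias from the acyclic C9 is weak and the catalyst may be mismatched) and slow insertion at a CH2 that is hindered by the quaternary C9 and inductively deactivated by the β-silyloxy group, which lets carbene dimerisation and azine formation take over. The fallback abandons C–H selection and sets C8 and C9 in the reverse order; it sets out from 6 and rejoins at 14. Iodination of 6 at C3 with N-iodosuccinimide gives 1-(2,4,6-trihydroxy-3-iodo-5-methylphenyl)-2-methylpropan-1-one F2. Palladium-catalysed heteroannulation with isoprene (Pd(OAc)2, chiral phosphine, NaHCO3, DMF) closes ring B through the non-chelated, more acidic O4 and gives 1-[(2S)-4,6-dihydroxy-7-methyl-2-(prop-1-en-2-yl)-2,3-dihydro-1-benzofuran-5-yl]-2-methylpropan-1-one F3. Lemieux–Johnson cleavage (OsO4 cat., NaIO4) gives 1-[(2S)-2-acetyl-4,6-dihydroxy-7-methyl-2,3-dihydro-1-benzofuran-5-yl]-2-methylpropan-1-one F4. Excess (4-methylpent-3-en-1-yl)magnesium bromide F5, made from 5-bromo-2-methylpent-2-ene and magnesium, then adds at −78 °C under chelation control (magnesium between O4 and the acetyl oxygen, attack anti to C7). This should give the (8S,9S) carbinol 14, the aryl ketone being protected as its magnesium phenoxide chelate.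

**Step 12 (C1 prenylation).** The most likely failures are O-alkylation that does not funnel to carbon, retro-Claisen loss of the isobutyryl group from the product, and weak facial bias, since methyl and prenyl at C5 differ little in size at the 1,3-distance. The fallback sets out from 15 and uses a smaller electrophile for which ligand control of a dicarbonyl nucleophile is well established. Palladium-catalysed asymmetric allylic alkylation with allyl acetate (Pd2(dba)3, Trost ligand, THF) gives the C1-allyl compound (2S,5R,7S)-2-[(2S)-2-hydroxy-6-methylhept-5-en-2-yl]-7-methyl-7-(3-methylbut-2-en-1-yl)-5-(2-methylpropanoyl)-5-(prop-2-en-1-yl)-2,3-dihydro-1-benzofuran-4,6(5H,7H)-dione F6. Cross-metathesis with 2-methylbut-2-ene (second-generation Grubbs catalyst) then converts allyl into prenyl and rejoins the route at 16.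

**Step 6 (formylation).** The most likely failures are condensation of the hydroxymethyl intermediate with a second arene (methylene-bridged dimer, a known tendency of phloroglucinols with formaldehyde) and sluggish reaction because magnesium is held in the ketone chelate. The fallback sets out from 8 and introduces C7 by carbonylation instead of electrophilic substitution. Iodination at C3 with N-iodosuccinimide at low temperature gives 1-[2,6-dihydroxy-4-{[(2S)-2-hydroxy-2,6-dimethylhept-5-en-1-yl]oxy}-3-iodo-5-methylphenyl]-2-methylpropan-1-one F7. Silylation as in step 7 gives its tris(tert-butyldimethylsilyl) ether F8. Palladium-catalysed reductive carbonylation (PdCl2(PPh3)2, CO, Et3SiH, Et3N, toluene) then gives the aldehyde and rejoins the route at 10.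

## Further compounds

F1 | step 11 | (2S,7R)-4-hydroxy-2-[(2S)-2-hydroxy-6-methylhept-5-en-2-yl]-7-methyl-7-(3-methylbut-2-en-1-yl)-5-(2-methylpropanoyl)-2,3-dihydro-1-benzofuran-6(7H)-one | CC(C)=CCC[C@](C)(O)[C@@H]1CC2=C(O1)[C@@](C)(CC=C(C)C)C(=O)C(C(=O)C(C)C)=C2O
F2 | step 9 | 1-(2,4,6-trihydroxy-3-iodo-5-methylphenyl)-2-methylpropan-1-one | CC(C)C(=O)c1c(O)c(I)c(O)c(C)c1O
F3 | step 9 | 1-[(2S)-4,6-dihydroxy-7-methyl-2-(prop-1-en-2-yl)-2,3-dihydro-1-benzofuran-5-yl]-2-methylpropan-1-one | CC(=C)[C@@H]1Cc2c(O1)c(C)c(O)c(C(=O)C(C)C)c2O
F4 | step 9 | 1-[(2S)-2-acetyl-4,6-dihydroxy-7-methyl-2,3-dihydro-1-benzofuran-5-yl]-2-methylpropan-1-one | CC(=O)[C@@H]1Cc2c(O1)c(C)c(O)c(C(=O)C(C)C)c2O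
F5 | step 9 | (4-methylpent-3-en-1-yl)magnesium bromide | CC(C)=CCC[Mg]Br
F6 | step 12 | (2S,5R,7S)-2-[(2S)-2-hydroxy-6-methylhept-5-en-2-yl]-7-methyl-7-(3-methylbut-2-en-1-yl)-5-(2-methylpropanoyl)-5-(prop-2-en-1-yl)-2,3-dihydro-1-benzofuran-4,6(5H,7H)-dione | CC(C)=CCC[C@](C)(O)[C@@H]1CC2=C(O1)[C@](C)(CC=C(C)C)C(=O)[C@](CC=C)(C(=O)C(C)C)C2=O
F7 | step 6 | 1-[2,6-dihydroxy-4-{[(2S)-2-hydroxy-2,6-dimethylhept-5-en-1-yl]oxy}-3-iodo-5-methylphenyl]-2-methylpropan-1-one | CC(C)=CCC[C@](C)(O)COc1c(I)c(O)c(C(=O)C(C)C)c(O)c1C
F8 | step 6 | 1-[2,6-bis[(tert-butyldimethylsilyl)oxy]-4-{[(2S)-2-[(tert-butyldimethylsilyl)oxy]-2,6-dimethylhept-5-en-1-yl]oxy}-3-iodo-5-methylphenyl]-2-methylpropan-1-one | CC(C)=CCC[C@](C)(O[Si](C)(C)C(C)(C)C)COc1c(I)c(O[Si](C)(C)C(C)(C)C)c(C(=O)C(C)C)c(O[Si](C)(C)C(C)(C)C)c1C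
A1 | alternative 1 | (6S)-3,5-dihydroxy-6-methyl-6-(3-methylbut-2-en-1-yl)-2-(2-methylpropanoyl)cyclohexa-2,4-dien-1-one (enol form of the trione) | OC1=CC(O)=C(C(=O)C(C)C)C(=O)[C@@]1(C)CC=C(C)C
A2 | alternative 1 | 5-methylhexane-2,4-dione | CC(=O)CC(=O)C(C)C
A3 | alternative 1 | methyl (2S)-2-(1H-imidazole-1-carbonyl)-2,5-dimethylhex-4-enoate | COC(=O)[C@@](C)(CC=C(C)C)C(=O)n1ccnc1
A4 | alternative 2 | (2S,7S)-7-methyl-7-(3-methylbut-2-en-1-yl)-2-[(2S)-6-methyl-2-(triethylsilyloxy)hept-5-en-2-yl]-2,3-dihydro-1-benzofuran-4,6(5H,7H)-dione | CC(C)=CCC[C@](C)(O[Si](CC)(CC)CC)[C@@H]1CC2=C(O1)[C@](C)(CC=C(C)C)C(=O)CC2=O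
A5 | alternative 2 | 2,2-dimethyl-1,3-dioxin-4-one bearing at its 6-position the quaternary carbon (methyl, prenyl) that is bonded to the enol-ether carbon of the (2S)-2-[(2S)-6-methyl-2-(triethylsilyloxy)hept-5-en-2-yl]-2,3-dihydrofuran | CC1(C)OC(=O)C=C(O1)[C@@](C)(CC=C(C)C)C1=CC[C@H](O1)[C@](C)(CCC=C(C)C)O[Si](CC)(CC)CC
A6 | alternative 3 | (2S)-4,6-bis(methoxymethoxy)-7-methyl-2-(prop-1-en-2-yl)-2,3-dihydro-1-benzofuran | CC(=C)[C@@H]1Cc2c(O1)c(C)c(OCOC)cc2OCOC
A7 | alternative 3 | 2-iodo-3,5-bis(methoxymethoxy)-6-methylphenol | Cc1c(O)c(I)c(OCOC)cc1OCOC
A8 | alternative 3 | isoprene (2-methylbuta-1,3-diene) | CC(=C)C=C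
A9 | alternative 3 | 1-[(2S)-4,6-bis(methoxymethoxy)-7-methyl-2,3-dihydro-1-benzofuran-2-yl]ethan-1-one | CC(=O)[C@@H]1Cc2c(O1)c(C)c(OCOC)cc2OCOC
A10 | alternative 3 | (4-methylpent-3-en-1-yl)magnesium bromide | CC(C)=CCC[Mg]Br
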